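**Plan**

- Retrosynthesis: the C4–C4a bond of the dihydropyran (O1–C2–C3=C4–C4a–C8a) is cut first, which rearomatises the carbocycle to an aryl 1,1-dimethylpropargyl ether. The O–CMe2 bond, the two aryl–prenyl bonds and the aryl–acyl bond are then cut, back to phloroglucinol.
- Enabling feature: C4a and C8, the two carbons flanking the ether carbon C8a, both carry prenyl, and C5=O and C7–OH flank the acyl carbon C6. The carbocycle is therefore a dearomatised 3,5-diprenyl-4-O-alkyl acylphloroglucinol, whose aromatic form is symmetric with two blocked, homotopic ortho carbons.
- Forward: phloroglucinol 1 + isobutyryl chloride 2 → acylphloroglucinol 3; 3 + chloroalkyne 4 → 4-O-propargyl ether 5; 5 + prenyl bromide 6 → diprenyl ether 7; 7 → target 8. The carbocycle comes from 1, and the dihydropyran is the only ring closed, in the last step.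
- Ring closure: a gold(I)-catalysed dearomative 6-endo-dig cycloisomerisation of 7.
- Stereochemistry: the single stereocentre (4aR, quaternary) is set in the ring closure by catalyst-controlled desymmetrisation of 7. It is formed in the last step and cannot epimerise.

Key step: step 4

Assumption: the sense of induction of the chiral gold catalyst cannot be predicted with confidence; whichever ligand antipode favours the 4aR product in a small-scale test is to be used.
Assumption: the enol form drawn for 8 (C5 ketone, C7 enol) is taken to equilibrate freely with the other enol forms of the same compound, so no step is needed to set it.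

**Route**

Step 1
Reactants: 1 phloroglucinol; 2 isobutyryl chloride
Product: 3 phlorisobutyrophenone (2-methyl-1-(2,4,6-trihydroxyphenyl)propan-1-one)
Conditions: AlCl3 (3.5 equiv), PhNO2–CH2Cl2, 0 → 45 °C; then ice/1 M HCl
Reagents that add atoms: none
Why: Friedel–Crafts acylation of the triply activated arene should stop after one acyl group because the aluminium-chelated aryl ketone is deactivated; no stereocentre is formed.

Step 2
Reactants: 3 phlorisobutyrophenone; 4 3-chloro-3-methylbut-1-yne
Product: 5 1-[2,6-dihydroxy-4-(2-methylbut-3-yn-2-yloxy)phenyl]-2-methylpropan-1-one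
Conditions: 4 (1.1 equiv), DBU (1.3 equiv), CuCl2·2H2O (1 mol %), MeCN, 0 °C
Reagents that add atoms: none
Why: Copper-catalysed propargylic etherification (substitution through a copper acetylide/allenylidene) should take place at the 4-OH, which is the most acidic phenol (para to the acyl group), is not hydrogen bonded to the ketone and has two unsubstituted neighbours, whereas the 2- and 6-OH are chelated or flanked by the acyl group; no stereocentre is formed.

Step 3
Reactants: 5 1-[2,6-dihydroxy-4-(2-methylbut-3-yn-2-yloxy)phenyl]-2-methylpropan-1-one; 6 prenyl bromide
Product: 7 1-[2,6-dihydroxy-3,5-bis(3-methylbut-2-en-1-yl)-4-(2-methylbut-3-yn-2-yloxy)phenyl]-2-methylpropan-1-one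
Conditions: 6 (2.2 equiv), 10 % aq. KOH, 0 °C → rt; then citric acid to pH 5
Reagents that add atoms: none
Why: Base-mediated C-prenylation of an acylphloroglucinol phenoxide in water, the reaction type by which deoxyhumulones are made, should alkylate C3 and C5, the only free ring carbons and each ortho to one and para to the other phenoxide oxygen, while the tertiary propargyl ether and the terminal alkyne are inert to cold aqueous alkali; the product is symmetric and has no stereocentre.

Step 4
Reactants: 7 1-[2,6-dihydroxy-3,5-bis(3-methylbut-2-en-1-yl)-4-(2-methylbut-3-yn-2-yloxy)phenyl]-2-methylpropan-1-one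
Product: 8 (4aR)-7-hydroxy-2,2-dimethyl-4a,8-bis(3-methylbut-2-en-1-yl)-6-(2-methylpropanoyl)-2H-chromen-5(4aH)-one
Conditions: (DTBM-SEGPHOS)(AuCl)2 (2.5 mol %, the enantiomer that delivers the 4aR product), AgNTf2 (5 mol %), 4 Å MS, toluene, −20 °C → rt; Et3N quench
Reagents that add atoms: none
Why: Proposed new method: the cationic gold(I) centre should π-activate the terminal alkyne of 7, a prenylated ortho carbon of the arene (ortho or para to all three ring oxygens and therefore strongly nucleophilic) should attack the terminal alkyne carbon anti to gold, the catalyst-bound cyclohexadienyl cation, which has no ring hydrogen to lose, should be discharged by loss of the proton of the adjacent phenol (this oxygen becomes the C5 ketone of 8), and protodeauration of the vinyl–gold bond at C3 should then release 8 and the catalyst. The closest known reaction types are the gold- or platinum-catalysed hydroarylation of aryl 1,1-dimethylpropargyl ethers to 2,2-dimethyl-2H-chromenes and the gold-catalysed dearomative alkyne carbocyclisation of phenols to cyclohexadienones; their merger on an ether with both ortho positions blocked, and its enantioselective desymmetrising form, are not established. The dihydropyran closes in the 6-endo-dig mode (C4–C4a bond), the mode regularly followed by aryl propargyl ethers with a terminal alkyne, whereas 5-exo closure would place a strained exocyclic alkene on a five-membered ring. The only stereocentre, C4a, is created in the C–C bond-forming step, in which the chiral bisphosphine–digold catalyst has to choose between the two enantiotopic faces of either ortho carbon of symmetric 7; the bulky 3,5-di-tert-butyl-4-methoxyphenyl groups that enclose the P–Au–alkyne axis are the controlling element. The step needs attack by carbon in preference to oxygen or the prenyl alkenes, and dearomatisation in place of chromene formation: both ortho carbons carry prenyl so that rearomatisation is impossible, the free 2- and 6-OH groups supply the proton loss that traps the cation before any 1,2-shift, the phenols cannot reach the alkyne, and the prenyl alkenes are 1,8-enyne partners that would have to close seven- or eight-membered rings. The new centre is quaternary and cannot epimerise afterwards.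

**Compound list**

1 | phloroglucinol (benzene-1,3,5-triol) | Oc1cc(O)cc(O)c1 | starting material
2 | isobutyryl chloride (2-methylpropanoyl chloride) | CC(C)C(Cl)=O | starting material
3 | phlorisobutyrophenone (2-methyl-1-(2,4,6-trihydroxyphenyl)propan-1-one) | CC(C)C(=O)c1c(O)cc(O)cc1O | intermediate
4 | 3-chloro-3-methylbut-1-yne | C#CC(C)(C)Cl | starting material
5 | 1-[2,6-dihydroxy-4-(2-methylbut-3-yn-2-yloxy)phenyl]-2-methylpropan-1-one | CC(C)C(=O)c1c(O)cc(OC(C)(C)C#C)cc1O | intermediate
6 | prenyl bromide (1-bromo-3-methylbut-2-ene) | CC(C)=CCBr | starting material
7 | 1-[2,6-dihydroxy-3,5-bis(3-methylbut-2-en-1-yl)-4-(2-methylbut-3-yn-2-yloxy)phenyl]-2-methylpropan-1-one | CC(C)C(=O)c1c(O)c(CC=C(C)C)c(OC(C)(C)C#C)c(CC=C(C)C)c1O | intermediate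
8 | (4aR)-7-hydroxy-2,2-dimethyl-4a,8-bis(3-methylbut-2-en-1-yl)-6-(2-methylpropanoyl)-2H-chromen-5(4aH)-one | CC(C)=CCC1=C2OC(C)(C)C=C[C@@]2(CC=C(C)C)C(=O)C(C(=O)C(C)C)=C1O | target

**Step count**

Total steps: 4. Longest linear sequence: 4 steps (1 → 3 → 5 → 7 → 8).

**Steps most likely to fail**

1. Step 4 (Proposed new method). The chiral information sits trans to the alkyne on a linear gold centre and may not discriminate the two enantiotopic faces of either ortho carbon, so the enantiomeric excess may be low. Acid-type heterolysis of the tertiary propargylic C–O bond, or hydroalkoxylation of a prenyl alkene by a neighbouring phenol, may also overtake the carbocyclisation. The fallback sets out from 7 and comes back at 8, using known reaction types only. Thermal aryl propargyl Claisen rearrangement of 7 (xylene, about 130 °C, kept as cool and short as the [3,3] shift allows so that the dienone does not undergo intramolecular cycloaddition) stops at the dienone stage because both ortho positions are blocked. It should give racemic 3,5-dihydroxy-2,6-bis(3-methylbut-2-en-1-yl)-6-(3-methylbuta-1,2-dien-1-yl)-4-(2-methylpropanoyl)cyclohexa-2,4-dien-1-one F1. Silver(I)-catalysed 6-endo cycloisomerisation of its β-allenyl enol (AgNO3 cat., acetone, rt; the β-hydroxyallene → 3,6-dihydro-2H-pyran type) should then give racemic 7-hydroxy-2,2-dimethyl-4a,8-bis(3-methylbut-2-en-1-yl)-6-(2-methylpropanoyl)-2H-chromen-5(4aH)-one F2. Preparative chromatography on a chiral stationary phase would deliver 8.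

2. Step 3. O-Prenylation of the phenoxides and over-alkylation (a third, geminal prenylation with dearomatisation) may compete with the double C-alkylation, since the 4-ether makes the ring less nucleophilic than a free phloroglucinol. The fallback sets out from 3 and comes back at 7, with the order of C–C and C–O bond formation reversed. Double C-prenylation of the free triphenol 3 (6, aq. KOH, 0 °C), a documented transformation, should give deoxycohumulone (2-methyl-1-[2,4,6-trihydroxy-3,5-bis(3-methylbut-2-en-1-yl)phenyl]propan-1-one) F3. Copper-catalysed propargylic etherification of F3 with 4 (DBU, CuCl2 cat., MeCN, 0 °C) at its most acidic phenol, the 4-OH para to the acyl group, should then give 7.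

3. Step 2. Site selection among the three phenolic oxygens may be incomplete (bis-etherification), and the ambident phloroglucinol anion may be propargylated at carbon. The fallback sets out from 3 and comes back at 5, replacing substrate control with protecting groups. Peracetylation (Ac2O, pyridine, DMAP) should give 2-(2-methylpropanoyl)benzene-1,3,5-triyl triacetate F4. Selective thiolysis of the least hindered and most activated acetate, para to the ketone (PhSH, imidazole, NMP, 0 °C), should give 5-hydroxy-2-(2-methylpropanoyl)-1,3-phenylene diacetate F5. Copper-catalysed etherification of the only free phenol with 4 should give 5-(2-methylbut-3-yn-2-yloxy)-2-(2-methylpropanoyl)-1,3-phenylene diacetate F6, and methanolysis (K2CO3 cat., MeOH, 0 °C) should return 5.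

**Further compounds**

F1 | step 4 | racemic 3,5-dihydroxy-2,6-bis(3-methylbut-2-en-1-yl)-6-(3-methylbuta-1,2-dien-1-yl)-4-(2-methylpropanoyl)cyclohexa-2,4-dien-1-one | CC(C)=CCC1=C(O)C(C(=O)C(C)C)=C(O)C(CC=C(C)C)(C=C=C(C)C)C1=O
F2 | step 4 | racemic 7-hydroxy-2,2-dimethyl-4a,8-bis(3-methylbut-2-en-1-yl)-6-(2-methylpropanoyl)-2H-chromen-5(4aH)-one | CC(C)=CCC1=C2OC(C)(C)C=CC2(CC=C(C)C)C(=O)C(C(=O)C(C)C)=C1O
F3 | step 3 | deoxycohumulone (2-methyl-1-[2,4,6-trihydroxy-3,5-bis(3-methylbut-2-en-1-yl)phenyl]propan-1-one) | CC(C)C(=O)c1c(O)c(CC=C(C)C)c(O)c(CC=C(C)C)c1O
F4 | step 2 | 2-(2-methylpropanoyl)benzene-1,3,5-triyl triacetate | CC(C)C(=O)c1c(OC(C)=O)cc(OC(C)=O)cc1OC(C)=O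
F5 | step 2 | 5-hydroxy-2-(2-methylpropanoyl)-1,3-phenylene diacetate | CC(C)C(=O)c1c(OC(C)=O)cc(O)cc1OC(C)=O
F6 | step 2 | 5-(2-methylbut-3-yn-2-yloxy)-2-(2-methylpropanoyl)-1,3-phenylene diacetate | CC(C)C(=O)c1c(OC(C)=O)cc(OC(C)(C)C#C)cc1OC(C)=O
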